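(The readings are simulated with constants of no real substance, noise included.)

In a one-step world starting material would turn into target and the flask would stop there, but here the side product takes up one starting material and one target, and it is counted as two.

the same everywhere: free catalyst 1.3 mM
- north-east: starting material 20 mM; coupling partner 22 mM; run made earlier
- south-east: starting material 20 mM; coupling partner 11 mM; run made earlier
- north-west: starting material 20 mM; coupling partner 16 mM; run made earlier
- oak: starting material 20 mM (fed, over 3.0 h); coupling partner 22.0 mM; all else is in the flask from the start; the feed brings no volume worth counting; time 4.0 h
- birch: starting material 20 mM (in portions, 4, over 3.0 h); coupling partner 22.0 mM; first portion at the start, last at 3.0 h; time 4.0 h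
- alder: starting material 20 mM; coupling partner 22.0 mM (fed, over 3.0 h); all else is in the flask from the start; the feed brings no volume worth counting; time 4.0 h
- elm: starting material 20 mM; coupling partner 22.0 mM; everything together at the start; time 4.0 h
- ash: starting material 20 mM (fed, over 20 min); coupling partner 22.0 mM; all else is in the flask from the start; the feed brings no volume worth counting; time 4.0 h

- north-east (time / h: side product / %, target / %, starting material / %): 0.333: 7.1, 27.0, 60.6; 0.833: 24.9, 50.7, 23.8; 1.50: 35.8, 54.4, 10.3; 2.50: 44.9, 50.2, 5.7
- south-east (time / h: side product / %, target / %, starting material / %): 0.833: 21.7, 28.0, 49.1; 1.50: 38.3, 22.1, 40.7; 2.50: 52.4, 15.8, 32.0; 3.00: 57.3, 12.3, 31.0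
- north-west (time / h: side product / %, target / %, starting material / %): 0.250: 3.6, 18.5, 72.4; 0.667: 18.2, 37.4, 41.8; 1.33: 36.6, 37.4, 25.3; 3.00: 59.0, 27.3, 14.8

(readings scatter by 0.5 percentage points)

- a species is counted by the starting material in it: one side product counts as two
- the numbers in the tables scatter by 0.5 percentage points (one standard deviation)

* the flask with the highest amount of side product, in percent of the starting material charged ("all alike" if they lie within 1.5 percentage points) (oak / birch / alder / elm / ash / all alike)
* final side product, as a percentage of the starting material charged, in oak
* final side product, as a percentage of the starting material charged, in birch
* final side product, as a percentage of the starting material charged, in alder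
* final side product, as a percentage of the starting material charged, in elm
* final side product, as a percentage of the starting material charged, in ash

So each side product holds a target once made, and you can add up the target ever made as the target in the flask plus half of the side product. In the north-east run, which has the charges of elm, that sum reads 72.3% at 1.50 h and 72.7% at 2.50 h. That is flat within a scatter of 0.5 percentage points, and it stands below the coupling partner charged, 110% of the starting material. So you should read the coupling as finished, with some partner lost another way.

From here the reckoning is my own. Once no more target is made and the starting material is gone, target and side product add up to the whole charge, so the side product ends at twice the shortfall of target ever made below that charge. For the north-east run that reading gives 54.7%, and I call it the side-product ceiling. A flask below its ceiling at 4.0 h still holds starting material, so each recipe has to be asked two things: how much target it made, and how near its ceiling it stands.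

The forecast names alder highest, at 56%, with ash at 52%, elm at 51%, oak at 49% and birch at 48%, on the ground that “Feeding partner keeps starting material high while target builds”.

The flasks give 48.8% in oak, 44.6% in birch, 47.2% in alder, 50.3% in elm and 53.2% in ash, so ash holds the most.

    coupling partner + free catalyst → catalyst intermediate A (k = 1.20 M⁻¹ s⁻¹)
    starting material + catalyst intermediate A ⇌ catalyst intermediate B (K = 730 M⁻¹, k = 13.0 M⁻¹ s⁻¹)
    catalyst intermediate B → free catalyst + target (k = 0.00590 s⁻¹)
    coupling partner → decomposed reagent (k = 2.60 × 10⁻⁴ s⁻¹)
    starting material + target → side product (k = 0.0150 M⁻¹ s⁻¹)

Alder, with 0% starting material left, has made 76.4% of target, more than the 72.7% read in the north-east run, so its 47.2% stands on its own ceiling, below the 54.7% of that run. Ash at 4.00 h, with 0% of its coupling partner, the limiting reagent, left, has made 69.9%, which gives a ceiling of 60.2%, and its 3.55% starting material has a half-life of 1.5 h by reaction with target, shorter than the 11.0 h to a later reading, and at 15 h ash holds 60.2% side product.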